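**Plan**
- The aldehyde and the three hydroxyls are unmasked last (acetal, benzyl ethers). The benzylic CH2 of the side chain is traced back to an aryl ketone. The retrosynthesis then cuts C4–O and C5–C(acyl) together, as the insertion of a benzofuran-4,5-yne into the C–O bond of a carboxylic acid.
- What makes this possible: on ring A, C4 bears a hydroxyl and the neighbouring C5 a carbon chain, and the methoxy group on C6, next to C5, polarises a C4≡C5 triple bond so that oxygen goes to C4 and carbon to C5.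
- The aryne precursor (C4 silyl, C5 triflate) comes from a 5-hydroxybenzofuran by C4 bromination and a retro-Brook shift. The furan ring (O1–C2 and C3–C3a) is cut back to methoxy-1,4-benzoquinone and an aroylacetate.
- Forward: ring B is bought as an acetophenone and turned into the β-ketoester; the furan ring closes onto the quinone-derived ring A; the ester becomes an acetal; the silyl triflate is made; the chain is joined; then deoxygenation and deprotection.
- Stereochemistry: the target has no stereocentre, so none has to be set.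

Key step: step 11

Remark: the tertiary alcohol is carried as a benzyl ether, because a silyl ether would be exposed to CsF at 125 °C and the freed β-hydroxy ketone could undergo retro-aldol cleavage. Compounds 1, 4 and 14 are taken as catalogue compounds.

**Step 1**
Reactants: 1 1-[4-(benzyloxy)-2-hydroxyphenyl]ethanone
Product: 2 1-[4-(benzyloxy)-2-methoxyphenyl]ethanone
Conditions: MeI, K2CO3, DMF, 50 °C
Reagents that add atoms: iodomethane, CI
Why: Williamson O-methylation of the chelated ortho-hydroxyl should go cleanly in DMF with K2CO3, the only acidic site being this phenol.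

**Step 2**
Reactants: 2 1-[4-(benzyloxy)-2-methoxyphenyl]ethanone
Product: 3 ethyl 3-[4-(benzyloxy)-2-methoxyphenyl]-3-oxopropanoate
Conditions: NaH, (EtO)2CO, THF, reflux; then AcOH
Reagents that add atoms: diethyl carbonate, CCOC(=O)OCC
Why: Crossed Claisen condensation of the methyl ketone enolate with diethyl carbonate, driven by irreversible deprotonation of the β-ketoester formed.

**Step 3**
Reactants: 3 ethyl 3-[4-(benzyloxy)-2-methoxyphenyl]-3-oxopropanoate; 4 methoxy-1,4-benzoquinone
Product: 6 ethyl 2-[4-(benzyloxy)-2-methoxyphenyl]-5-hydroxy-6-methoxy-1-benzofuran-3-carboxylate, via hydroquinone Michael adduct 5 (not isolated)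
Conditions: Cu(OTf)2 (10 mol %), toluene, 100 °C
Reagents that add atoms: none
Why: Nenitzescu-type benzofuran synthesis: the ketoester enol adds to the quinone carbon that is β to the carbonyl not deactivated by the methoxy group (Michael addition), and the adjacent hydroquinone hydroxyl then condenses with the aryl ketone to close the furan ring, which places OH on C5 and OMe on C6.

**Step 4**
Reactants: 6 ethyl 2-[4-(benzyloxy)-2-methoxyphenyl]-5-hydroxy-6-methoxy-1-benzofuran-3-carboxylate
Product: 7 ethyl 2-[4-(benzyloxy)-2-methoxyphenyl]-4-bromo-5-hydroxy-6-methoxy-1-benzofuran-3-carboxylate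
Conditions: NBS (1.0 equiv), i-Pr2NH (10 mol %), CH2Cl2, −20 to 0 °C, dark
Reagents that add atoms: N-bromosuccinimide, O=C1CCC(=O)N1Br
Why: Amine-catalysed ortho-selective electrophilic bromination of a phenol; C4 is the only free position ortho to the free C5 hydroxyl, which activates more strongly than the ether oxygens at C7 and on ring B, and the C3 ester conjugated through C2 damps ring B.

**Step 5**
Reactants: 7 ethyl 2-[4-(benzyloxy)-2-methoxyphenyl]-4-bromo-5-hydroxy-6-methoxy-1-benzofuran-3-carboxylate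
Product: 8 2-[4-(benzyloxy)-2-methoxyphenyl]-4-bromo-3-(hydroxymethyl)-6-methoxy-1-benzofuran-5-ol
Conditions: i-Bu2AlH (4 equiv), CH2Cl2, −78 to 0 °C; Rochelle salt work-up
Reagents that add atoms: none
Why: Hydride reduction of the ester to the primary alcohol with i-Bu2AlH, which leaves the aryl bromide and the ethers alone; the phenol is carried as its aluminium phenoxide.

**Step 6**
Reactants: 8 2-[4-(benzyloxy)-2-methoxyphenyl]-4-bromo-3-(hydroxymethyl)-6-methoxy-1-benzofuran-5-ol
Product: 9 2-[4-(benzyloxy)-2-methoxyphenyl]-4-bromo-5-hydroxy-6-methoxy-1-benzofuran-3-carbaldehyde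
Conditions: MnO2 (activated, excess), CH2Cl2, rt
Reagents that add atoms: none
Why: MnO2 oxidation is selective for the heterobenzylic alcohol and stops at the aldehyde, and the bromophenol should tolerate this mild heterogeneous oxidant.

**Step 7**
Reactants: 9 2-[4-(benzyloxy)-2-methoxyphenyl]-4-bromo-5-hydroxy-6-methoxy-1-benzofuran-3-carbaldehyde
Product: 10 2-[4-(benzyloxy)-2-methoxyphenyl]-4-bromo-3-(dimethoxymethyl)-6-methoxy-1-benzofuran-5-ol
Conditions: HC(OMe)3, MeOH, PPTS (cat.), 50 °C; then Et3N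
Reagents that add atoms: trimethyl orthoformate, COC(OC)OC; methanol, CO
Why: Acid-catalysed acetalisation driven by the orthoformate as water scavenger; the acetal masks the aldehyde against the organolithium, the aryne and the hydride steps that follow.

**Step 8**
Reactants: 10 2-[4-(benzyloxy)-2-methoxyphenyl]-4-bromo-3-(dimethoxymethyl)-6-methoxy-1-benzofuran-5-ol
Product: 13 2-[4-(benzyloxy)-2-methoxyphenyl]-3-(dimethoxymethyl)-6-methoxy-4-(trimethylsilyl)-1-benzofuran-5-yl trifluoromethanesulfonate, via aryl trimethylsilyl ether 11 (not isolated), via lithium 4-silylphenoxide 12 (not isolated)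
Conditions: HMDS, THF, 65 °C, then evaporate; n-BuLi, THF, −78 °C; PhNTf2, −78 °C to rt
Reagents that add atoms: hexamethyldisilazane, C[Si](C)(C)N[Si](C)(C)C; N-phenylbis(trifluoromethanesulfonimide), O=S(=O)(N(c1ccccc1)S(=O)(=O)C(F)(F)F)C(F)(F)F
Why: O-silylation, bromine–lithium exchange at C4 and the 1,3 O-to-C silyl shift (retro-Brook rearrangement) form the standard entry to ortho-silylaryl triflates from ortho-bromophenols; the lithium phenoxide released is triflated in the same flask with PhNTf2, which is non-acidic and spares the acetal.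

**Step 9**
Reactants: 14 ethyl 3-hydroxy-3-methylbutanoate
Product: 15 ethyl 3-(benzyloxy)-3-methylbutanoate
Conditions: 2-benzyloxy-1-methylpyridinium triflate (2 equiv), MgO, PhCF3, 83 °C
Reagents that add atoms: 2-benzyloxy-1-methylpyridinium triflate, C[n+]1ccccc1OCc1ccccc1.[O-]S(=O)(=O)C(F)(F)F
Why: Dudley benzylation transfers benzyl thermally under near-neutral, MgO-buffered conditions, which suits a tertiary β-hydroxy ester that would eliminate under strong base or strong acid.

**Step 10**
Reactants: 15 ethyl 3-(benzyloxy)-3-methylbutanoate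
Product: 16 3-(benzyloxy)-3-methylbutanoic acid
Conditions: LiOH, THF/H2O, rt; then dilute HCl to pH 3
Reagents that add atoms: lithium hydroxide, [Li+].[OH-]
Why: Saponification at room temperature should be faster than β-elimination of benzyloxide, and the benzyl ether is inert to hydroxide.

**Step 11**
Reactants: 13 2-[4-(benzyloxy)-2-methoxyphenyl]-3-(dimethoxymethyl)-6-methoxy-4-(trimethylsilyl)-1-benzofuran-5-yl trifluoromethanesulfonate; 16 3-(benzyloxy)-3-methylbutanoic acid
Product: 18 3-(benzyloxy)-1-{2-[4-(benzyloxy)-2-methoxyphenyl]-3-(dimethoxymethyl)-4-hydroxy-6-methoxy-1-benzofuran-5-yl}-3-methylbutan-1-one, via benzofuran-4,5-yne 17 (not isolated)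
Conditions: 16 (2 equiv), CsF (4 equiv), THF, 125 °C, sealed tube
Reagents that add atoms: none
Why: Fluoride removes the C4 silyl group and triflate leaves from C5 (Kobayashi aryne generation) to give aryne 17; the cesium carboxylate of 16 adds through oxygen to C4, the C5 aryl anion attacks the acyl carbon, and the four-membered hemiketal alkoxide opens to the C4 phenoxide and the C5 ketone, so C4–O and C5–C(acyl) form in one operation. The closest known reaction is the fluoride-mediated insertion of arynes from ortho-silylaryl triflates into the C–O bond of carboxylic acids, which gives ortho-hydroxyaryl ketones in hot THF and stops at the aryl ester at lower temperature. No ring is retained: the only closure is the transient 4-exo-trig attack of the aryl anion on the carbonyl, the ring reopens at once, and no stereocentre is formed. The step needs oxygen to attack C4 and not C5: the C6 methoxy group next to the triple bond stabilises negative charge at C5 inductively and distorts the aryne so that C4 is the more electrophilic terminus, the same control seen in 3-methoxybenzyne, and this has to outweigh the peri acetal on C3 and the native C5 preference of 4,5-fused arynes. It also needs acyl transfer to beat protonation of the C5 anion and the β-benzyloxy ketone to survive: excess CsF keeps the acid as its carboxylate, the high temperature favours the intramolecular acyl transfer, the product sits as a phenoxide conjugated with the ketone and so resists enolisation, and fluoride cannot remove the benzyl group.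

**Step 12**
Reactants: 18 3-(benzyloxy)-1-{2-[4-(benzyloxy)-2-methoxyphenyl]-3-(dimethoxymethyl)-4-hydroxy-6-methoxy-1-benzofuran-5-yl}-3-methylbutan-1-one
Product: 21 5-[3-(benzyloxy)-3-methylbutyl]-2-[4-(benzyloxy)-2-methoxyphenyl]-3-(dimethoxymethyl)-6-methoxy-1-benzofuran-4-ol, via aryl ethyl carbonate 19 (not isolated), via ortho-quinone methide 20 (not isolated)
Conditions: ClCO2Et, Et3N, THF, 0 °C; then NaBH4, H2O/THF, 0 °C to rt
Reagents that add atoms: none
Why: Reductive deoxygenation of an ortho-acylphenol through its carbonate: NaBH4 reduces the ketone, the alkoxide takes over the carbonate and expels it to give ortho-quinone methide 20, and hydride 1,4-addition gives the methylene compound under basic conditions that leave the acetal and benzyl ethers untouched.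

**Step 13**
Reactants: 21 5-[3-(benzyloxy)-3-methylbutyl]-2-[4-(benzyloxy)-2-methoxyphenyl]-3-(dimethoxymethyl)-6-methoxy-1-benzofuran-4-ol
Product: 22 3-(dimethoxymethyl)-5-(3-hydroxy-3-methylbutyl)-2-(4-hydroxy-2-methoxyphenyl)-6-methoxy-1-benzofuran-4-ol
Conditions: H2 (1 atm), Pd/C, EtOAc/EtOH, solid NaHCO3, rt
Reagents that add atoms: none
Why: Catalytic hydrogenolysis cleaves the aryl and the tertiary alkyl benzyl ether in one operation, while the tetrasubstituted furan double bond and the acetal (kept neutral by the buffer) should survive.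

**Step 14**
Reactants: 22 3-(dimethoxymethyl)-5-(3-hydroxy-3-methylbutyl)-2-(4-hydroxy-2-methoxyphenyl)-6-methoxy-1-benzofuran-4-ol
Product: 23 Ebenfuran VI, 4-hydroxy-5-(3-hydroxy-3-methylbutyl)-2-(4-hydroxy-2-methoxyphenyl)-6-methoxy-1-benzofuran-3-carbaldehyde
Conditions: PPTS (cat.), acetone/H2O (10:1), rt
Reagents that add atoms: water, O
Why: Acid-catalysed acetal hydrolysis; the oxocarbenium ion is stabilised by the furan oxygen, so a weak acid suffices and the tertiary alcohol should not ionise and cyclise onto the C4 phenol.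

**Compound list**
1 | 1-[4-(benzyloxy)-2-hydroxyphenyl]ethanone | CC(=O)c1ccc(OCc2ccccc2)cc1O | starting material
2 | 1-[4-(benzyloxy)-2-methoxyphenyl]ethanone | CC(=O)c1ccc(OCc2ccccc2)cc1OC | intermediate
3 | ethyl 3-[4-(benzyloxy)-2-methoxyphenyl]-3-oxopropanoate | CCOC(=O)CC(=O)c1ccc(OCc2ccccc2)cc1OC | intermediate
4 | methoxy-1,4-benzoquinone | COC1=CC(=O)C=CC1=O | starting material
5 | ethyl 3-[4-(benzyloxy)-2-methoxyphenyl]-2-(2,5-dihydroxy-4-methoxyphenyl)-3-oxopropanoate (racemic, not isolated) | CCOC(=O)C(C(=O)c1ccc(OCc2ccccc2)cc1OC)c1cc(O)c(OC)cc1O | intermediate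
6 | ethyl 2-[4-(benzyloxy)-2-methoxyphenyl]-5-hydroxy-6-methoxy-1-benzofuran-3-carboxylate | CCOC(=O)c1c(-c2ccc(OCc3ccccc3)cc2OC)oc2cc(OC)c(O)cc12 | intermediate
7 | ethyl 2-[4-(benzyloxy)-2-methoxyphenyl]-4-bromo-5-hydroxy-6-methoxy-1-benzofuran-3-carboxylate | CCOC(=O)c1c(-c2ccc(OCc3ccccc3)cc2OC)oc2cc(OC)c(O)c(Br)c12 | intermediate
8 | 2-[4-(benzyloxy)-2-methoxyphenyl]-4-bromo-3-(hydroxymethyl)-6-methoxy-1-benzofuran-5-ol | OCc1c(-c2ccc(OCc3ccccc3)cc2OC)oc2cc(OC)c(O)c(Br)c12 | intermediate
9 | 2-[4-(benzyloxy)-2-methoxyphenyl]-4-bromo-5-hydroxy-6-methoxy-1-benzofuran-3-carbaldehyde | O=Cc1c(-c2ccc(OCc3ccccc3)cc2OC)oc2cc(OC)c(O)c(Br)c12 | intermediate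
10 | 2-[4-(benzyloxy)-2-methoxyphenyl]-4-bromo-3-(dimethoxymethyl)-6-methoxy-1-benzofuran-5-ol | COC(OC)c1c(-c2ccc(OCc3ccccc3)cc2OC)oc2cc(OC)c(O)c(Br)c12 | intermediate
11 | trimethylsilyl ether of 10 at the C5 oxygen (not isolated) | COC(OC)c1c(-c2ccc(OCc3ccccc3)cc2OC)oc2cc(OC)c(O[Si](C)(C)C)c(Br)c12 | intermediate
12 | lithium 2-[4-(benzyloxy)-2-methoxyphenyl]-3-(dimethoxymethyl)-6-methoxy-4-(trimethylsilyl)-1-benzofuran-5-olate (not isolated) | [Li+].COC(OC)c1c(-c2ccc(OCc3ccccc3)cc2OC)oc2cc(OC)c([O-])c([Si](C)(C)C)c12 | intermediate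
13 | 2-[4-(benzyloxy)-2-methoxyphenyl]-3-(dimethoxymethyl)-6-methoxy-4-(trimethylsilyl)-1-benzofuran-5-yl trifluoromethanesulfonate | COC(OC)c1c(-c2ccc(OCc3ccccc3)cc2OC)oc2cc(OC)c(OS(=O)(=O)C(F)(F)F)c([Si](C)(C)C)c12 | intermediate
14 | ethyl 3-hydroxy-3-methylbutanoate | CCOC(=O)CC(C)(C)O | starting material
15 | ethyl 3-(benzyloxy)-3-methylbutanoate | CCOC(=O)CC(C)(C)OCc1ccccc1 | intermediate
16 | 3-(benzyloxy)-3-methylbutanoic acid | OC(=O)CC(C)(C)OCc1ccccc1 | intermediate
17 | 2-[4-(benzyloxy)-2-methoxyphenyl]-3-(dimethoxymethyl)-6-methoxy-4,5-didehydro-1-benzofuran (the 4,5-aryne, not isolated) | COC(OC)C1=C(c3ccc(OCc4ccccc4)cc3OC)OC2=C1C#CC(OC)=C2 | intermediate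
18 | 3-(benzyloxy)-1-{2-[4-(benzyloxy)-2-methoxyphenyl]-3-(dimethoxymethyl)-4-hydroxy-6-methoxy-1-benzofuran-5-yl}-3-methylbutan-1-one | COC(OC)c1c(-c2ccc(OCc3ccccc3)cc2OC)oc2cc(OC)c(C(=O)CC(C)(C)OCc3ccccc3)c(O)c12 | intermediate
19 | ethyl carbonate of 18 at the C4 oxygen (not isolated) | COC(OC)c1c(-c2ccc(OCc3ccccc3)cc2OC)oc2cc(OC)c(C(=O)CC(C)(C)OCc3ccccc3)c(OC(=O)OCC)c12 | intermediate
20 | 5-[3-(benzyloxy)-3-methylbutylidene]-2-[4-(benzyloxy)-2-methoxyphenyl]-3-(dimethoxymethyl)-6-methoxy-1-benzofuran-4(5H)-one (ortho-quinone methide, not isolated) | COC(OC)C1=C(c3ccc(OCc4ccccc4)cc3OC)OC2=C1C(=O)C(=CCC(C)(C)OCc1ccccc1)C(OC)=C2 | intermediate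
21 | 5-[3-(benzyloxy)-3-methylbutyl]-2-[4-(benzyloxy)-2-methoxyphenyl]-3-(dimethoxymethyl)-6-methoxy-1-benzofuran-4-ol | COC(OC)c1c(-c2ccc(OCc3ccccc3)cc2OC)oc2cc(OC)c(CCC(C)(C)OCc3ccccc3)c(O)c12 | intermediate
22 | 3-(dimethoxymethyl)-5-(3-hydroxy-3-methylbutyl)-2-(4-hydroxy-2-methoxyphenyl)-6-methoxy-1-benzofuran-4-ol | COC(OC)c1c(-c2ccc(O)cc2OC)oc2cc(OC)c(CCC(C)(C)O)c(O)c12 | intermediate
23 | Ebenfuran VI, 4-hydroxy-5-(3-hydroxy-3-methylbutyl)-2-(4-hydroxy-2-methoxyphenyl)-6-methoxy-1-benzofuran-3-carbaldehyde | COc1cc(O)ccc1-c1oc2cc(OC)c(CCC(C)(C)O)c(O)c2c1C=O | target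

**Step count**
Total: 14 steps. Longest linear sequence: 12 steps (steps 1–8 and 11–14); the acid branch is steps 9–10.

**Steps most likely to fail, with fallbacks**

Step 11. The C5 aryl anion may be protonated before it transfers the acyl group, so that only O-arylation occurs. Alternatively, benzyl alcohol may be lost from the β-benzyloxy ketone and the phenoxide may close onto the resulting enone. The fallback builds the chain from a one-carbon aryne insertion and sets out from 13. CsF in DMF should let the aryne insert into the formamide C=O bond under the same methoxy control, and aqueous work-up should give the salicylaldehyde 2-[4-(benzyloxy)-2-methoxyphenyl]-3-(dimethoxymethyl)-4-hydroxy-6-methoxy-1-benzofuran-5-carbaldehyde F1. Wittig olefination with Ph3P=CHC(O)CH3 in toluene should give the (E)-enone 4-{2-[4-(benzyloxy)-2-methoxyphenyl]-3-(dimethoxymethyl)-4-hydroxy-6-methoxy-1-benzofuran-5-yl}but-3-en-2-one F2. Hydrogenation over Pd/C should saturate the alkene and remove the benzyl ether to give the methyl ketone 4-[3-(dimethoxymethyl)-4-hydroxy-2-(4-hydroxy-2-methoxyphenyl)-6-methoxy-1-benzofuran-5-yl]butan-2-one F3. Excess MeMgBr in THF then adds to the ketone, and the route is rejoined at 22.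

Step 4. Bromine may be delivered to ring B (C5') or to C7 instead of C4. The fallback places silicon by directed ortho-metalation instead of through a halide and sets out from 6. The operations of steps 5–7 (i-Bu2AlH, then MnO2, then HC(OMe)3/PPTS) applied to 6 should give in turn:
- the alcohol 2-[4-(benzyloxy)-2-methoxyphenyl]-3-(hydroxymethyl)-6-methoxy-1-benzofuran-5-ol F4;
- the aldehyde 2-[4-(benzyloxy)-2-methoxyphenyl]-5-hydroxy-6-methoxy-1-benzofuran-3-carbaldehyde F5;
- the phenol acetal 2-[4-(benzyloxy)-2-methoxyphenyl]-3-(dimethoxymethyl)-6-methoxy-1-benzofuran-5-ol F6.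

Isopropyl isocyanate and Et3N should then give the carbamate 2-[4-(benzyloxy)-2-methoxyphenyl]-3-(dimethoxymethyl)-6-methoxy-1-benzofuran-5-yl N-isopropylcarbamate F7. N-silylation with TBSOTf/TMEDA, lithiation with n-BuLi/TMEDA at −78 °C at C4 (the only free position ortho to the carbamate) and a TMSCl quench should give the 4-trimethylsilyl carbamate F8. DBU and Et2NH in MeCN cleave the carbamate to the silylphenol 2-[4-(benzyloxy)-2-methoxyphenyl]-3-(dimethoxymethyl)-6-methoxy-4-(trimethylsilyl)-1-benzofuran-5-ol F9, and PhNTf2 in the same flask triflates it, rejoining the route at 13.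

Step 12. The hindered, hydrogen-bonded C4 phenol may resist carbonate formation, or the quinone methide may tautomerise to a styrene faster than it is reduced. The fallback removes the benzylic oxygen by hydrogenolysis and sets out from 18. NaBH4 in MeOH should give the racemic benzylic alcohol 5-[3-(benzyloxy)-1-hydroxy-3-methylbutyl]-2-[4-(benzyloxy)-2-methoxyphenyl]-3-(dimethoxymethyl)-6-methoxy-1-benzofuran-4-ol F10. Hydrogenolysis over Pd(OH)2/C under H2 should cleave the electron-rich ortho-hydroxybenzylic C–O bond together with both benzyl ethers, rejoining the route at 22.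

**Further compounds**
F1 | step 11 | 2-[4-(benzyloxy)-2-methoxyphenyl]-3-(dimethoxymethyl)-4-hydroxy-6-methoxy-1-benzofuran-5-carbaldehyde | COC(OC)c1c(-c2ccc(OCc3ccccc3)cc2OC)oc2cc(OC)c(C=O)c(O)c12
F2 | step 11 | (E)-4-{2-[4-(benzyloxy)-2-methoxyphenyl]-3-(dimethoxymethyl)-4-hydroxy-6-methoxy-1-benzofuran-5-yl}but-3-en-2-one | COC(OC)c1c(-c2ccc(OCc3ccccc3)cc2OC)oc2cc(OC)c(/C=C/C(C)=O)c(O)c12
F3 | step 11 | 4-[3-(dimethoxymethyl)-4-hydroxy-2-(4-hydroxy-2-methoxyphenyl)-6-methoxy-1-benzofuran-5-yl]butan-2-one | COC(OC)c1c(-c2ccc(O)cc2OC)oc2cc(OC)c(CCC(C)=O)c(O)c12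
F4 | step 4 | 2-[4-(benzyloxy)-2-methoxyphenyl]-3-(hydroxymethyl)-6-methoxy-1-benzofuran-5-ol | OCc1c(-c2ccc(OCc3ccccc3)cc2OC)oc2cc(OC)c(O)cc12
F5 | step 4 | 2-[4-(benzyloxy)-2-methoxyphenyl]-5-hydroxy-6-methoxy-1-benzofuran-3-carbaldehyde | O=Cc1c(-c2ccc(OCc3ccccc3)cc2OC)oc2cc(OC)c(O)cc12
F6 | step 4 | 2-[4-(benzyloxy)-2-methoxyphenyl]-3-(dimethoxymethyl)-6-methoxy-1-benzofuran-5-ol | COC(OC)c1c(-c2ccc(OCc3ccccc3)cc2OC)oc2cc(OC)c(O)cc12
F7 | step 4 | 2-[4-(benzyloxy)-2-methoxyphenyl]-3-(dimethoxymethyl)-6-methoxy-1-benzofuran-5-yl N-isopropylcarbamate | COC(OC)c1c(-c2ccc(OCc3ccccc3)cc2OC)oc2cc(OC)c(OC(=O)NC(C)C)cc12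
F8 | step 4 | 2-[4-(benzyloxy)-2-methoxyphenyl]-3-(dimethoxymethyl)-6-methoxy-4-(trimethylsilyl)-1-benzofuran-5-yl N-isopropylcarbamate | COC(OC)c1c(-c2ccc(OCc3ccccc3)cc2OC)oc2cc(OC)c(OC(=O)NC(C)C)c([Si](C)(C)C)c12
F9 | step 4 | 2-[4-(benzyloxy)-2-methoxyphenyl]-3-(dimethoxymethyl)-6-methoxy-4-(trimethylsilyl)-1-benzofuran-5-ol | COC(OC)c1c(-c2ccc(OCc3ccccc3)cc2OC)oc2cc(OC)c(O)c([Si](C)(C)C)c12
F10 | step 12 | 5-[3-(benzyloxy)-1-hydroxy-3-methylbutyl]-2-[4-(benzyloxy)-2-methoxyphenyl]-3-(dimethoxymethyl)-6-methoxy-1-benzofuran-4-ol (racemic) | COC(OC)c1c(-c2ccc(OCc3ccccc3)cc2OC)oc2cc(OC)c(C(O)CC(C)(C)OCc3ccccc3)c(O)c12
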